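The readings come from a simulation for substances that don't exist; the scatter is artificial.

The easy slip is to read the rate off the catalyst charged, when added ligand ties some of that catalyst up.

| flask | starting material | free catalyst | added ligand | remark |
|---|---|---|---|---|
| delta | 1 M | 1 mM | 0.38 mM | run made earlier |
| zeta | 1 M | 1 mM | 0.84 mM | run made earlier |
| alpha | 1 M | 0.50 mM | 0.56 mM | run made earlier |
| flask | 1.0 M | 1.0 mM | 0.56 mM |  |

- delta (time / h: product / %, starting material / %): 1.50: 6.7, 94.0; 4.00: 15.3, 88.7; 8.00: 30.2, 70.2; 20.0: 67.1, 30.5
- zeta (time / h: product / %, starting material / %): 1.50: 3.8, 96.5; 4.00: 10.9, 90.2; 8.00: 21.5, 76.7; 20.0: 47.8, 52.8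
- alpha (time / h: product / %, starting material / %): 2.50: 4.4, 95.7; 8.00: 10.9, 89.8; 12.0: 15.8, 82.5; 20.0: 27.1, 73.8

(scatter of a reading: 1 percentage point)

* apparent order in free catalyst when 5.0% of the starting material are converted (percent change of the rate of making product for one percent more free catalyst charged)
* factor on the rate of making product when 5.0% of the starting material are converted if free catalyst is charged twice over

- what was read earlier has a scatter of 1 percentage point, one standard deviation

Product climbs close to a straight line up to 8.00 h, so I take the rate at 5.0% conversion as product over time there: delta 0.0377 h⁻¹, zeta 0.0269 h⁻¹. Zeta thus reads at 0.712 of delta, a ratio that carries the scatter of the readings.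

Suppose the rate follows untied catalyst, and each added ligand ties one catalyst. Both runs must then share one quotient, and that asks for 0.762 mM untied in delta:

[untied catalyst] × [ligand left] / [tied catalyst] = 0.762 mM × 0.142 mM / 0.238 mM = 0.453 mM

I carry this quotient as the hold. For the flask it gives 0.667 mM untied, and 1.57 mM with the catalyst charge doubled:

order = 1.25, doubling factor = 2.35

The weak link is the supposition, since two runs made the hold. Alpha played no part, so test it there: 0.284 mM untied means 11.2% product at 8.00 h, and 10.9% was read, with a scatter of 1 percentage point.

The forecast says order 1.3 and doubling factor 2.4, the factor a little above mine, from a hold of 0.35 mM. Its ground: “Ligand suppresses the rate, which suggests it sequesters catalyst reversibly.”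

The flask gives order 1.3 and doubling factor 2.38.

    free catalyst + added ligand ⇌ idle complex, settled at all times (K = 26000 M⁻¹)
    starting material + free catalyst ⇌ catalyst intermediate (K = 11.0 M⁻¹, k = 5800 M⁻¹ h⁻¹)
    catalyst intermediate → free catalyst + product (k = 55.0 h⁻¹)

In the flask at 9.39 h, catalyst intermediate falls back 9.6 times faster than it goes on to product. At 5.0% conversion it holds 59.1% of the catalyst, against 6.25% free and 34.7% as idle complex, which sits off the working round. Counting intermediate and free catalyst together as untied, the flask at 2.00 h shows a hold of 0.396 mM, where the delta and zeta readings gave 0.453 mM. At 200 h, with starting material at 0%, the same quotient in the flask is 0.0385 mM.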